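The chroman pyran ring (O1', C2', C3', C4', C4a', C8a') is opened across C4'–C3' and O1'–C2'. O1' and the benzylic C4', ortho on the arene, are a masked ortho-quinone methide; the gem-dimethyl C2' can bear cationic character; the C3' carbinol can arrive as a C–B bond. One acid-catalysed [4+2] between this quinone methide and an isobutenylboronate therefore builds the ring, two bonds and the C3' stereocentre, and oxidation with retention then unveils the alcohol. The precursor is the complete, benzyl-protected (5R)-butenolide carrying a 4-hydroxy-3-(hydroxymethyl)benzyl group on C5, assembled by asymmetric phase-transfer benzylation.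

Key step: step 9

Remark on locants: in the text the butenolide is numbered O1, C2 (lactone carbonyl), C3 (enol oxygen), C4 (aryl), C5 (quaternary carbon), and the chroman carries primed locants. The systematic names use furan-2-carboxylate numbering, in which the quaternary carbon is C2, the aryl-bearing carbon is C3 and the benzyloxy-bearing carbon next to the lactone carbonyl is C4.

Assumption: the sense of induction in the two catalyst-controlled steps (7 and 9) cannot be predicted with confidence; the catalyst antipode or pseudoenantiomer that delivers 5R and 3'S is taken to be fixed in a first screening run.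

Step 1
Reactants: 1 methyl 3-formyl-4-hydroxybenzoate
Product: 2 methyl 4-hydroxy-3-(hydroxymethyl)benzoate
Conditions: NaBH4, MeOH/THF, 0 °C
Reagents that add atoms: none
Why: Borohydride reduction of the aryl aldehyde is chemoselective over the methyl ester and should give the salicyl alcohol directly.

Step 2
Reactants: 2 methyl 4-hydroxy-3-(hydroxymethyl)benzoate
Product: 3 methyl 2,2-dimethyl-4H-1,3-benzodioxine-6-carboxylate
Conditions: 2,2-dimethoxypropane, TsOH·H2O (cat.), acetone, rt
Reagents that add atoms: 2,2-dimethoxypropane, COC(C)(C)OC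
Why: Acid-catalysed transketalisation (acetonide formation) ties the phenol and the ortho hydroxymethyl group into a six-membered isopropylidene ketal, masking both hydroxyls for the hydride and base steps ahead.

Step 3
Reactants: 3 methyl 2,2-dimethyl-4H-1,3-benzodioxine-6-carboxylate
Product: 4 (2,2-dimethyl-4H-1,3-benzodioxin-6-yl)methanol
Conditions: LiAlH4, THF, 0 °C
Reagents that add atoms: none
Why: Hydride reduction of the aryl ester should give the primary benzylic alcohol, the ketal being inert to LiAlH4.

Step 4
Reactants: 4 (2,2-dimethyl-4H-1,3-benzodioxin-6-yl)methanol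
Product: 5 6-(bromomethyl)-2,2-dimethyl-4H-1,3-benzodioxine
Conditions: CBr4, PPh3, CH2Cl2, 0 °C
Reagents that add atoms: carbon tetrabromide, BrC(Br)(Br)Br
Why: Appel bromination converts the primary benzylic alcohol into the bromide through an alkoxyphosphonium ion under essentially neutral conditions that the acid-labile ketal tolerates; the electron-rich bromide should be used without storage.

Step 5
Reactants: 6 4-hydroxyphenylpyruvic acid; 7 methyl glyoxylate
Product: 9 methyl 4-hydroxy-3-(4-hydroxyphenyl)-5-oxo-2,5-dihydrofuran-2-carboxylate (racemic), via aldol adduct 8 (not isolated)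
Conditions: DBU (3 equiv), DMF, 0 °C to rt; then 1 N aq. HCl
Reagents that add atoms: none
Why: Aldol addition of the arylpyruvate enolate through its benzylic carbon to the aldehyde, then acid-promoted lactonisation and enolisation, is the established aldol–lactonisation route from arylpyruvic acids and aldehydes to 3-hydroxy-4-aryl butenolides; the C5 centre formed here is racemic and is planarised again in step 7.

Step 6
Reactants: 9 methyl 4-hydroxy-3-(4-hydroxyphenyl)-5-oxo-2,5-dihydrofuran-2-carboxylate (racemic)
Product: 10 methyl 4-(benzyloxy)-3-[4-(benzyloxy)phenyl]-5-oxo-2,5-dihydrofuran-2-carboxylate (racemic)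
Conditions: BnBr (2.0 equiv), K2CO3 (2.0 equiv), DMF, 0 °C to rt
Reagents that add atoms: benzyl bromide, BrCc1ccccc1
Why: Williamson O-alkylation, in which carbonate deprotonates the two acidic hydroxyls (enol and phenol) and their oxyanions are benzylated, while holding bromide and base at two equivalents at low temperature should keep the far less acidic C5–H of the product from being alkylated.

Step 7
Reactants: 10 methyl 4-(benzyloxy)-3-[4-(benzyloxy)phenyl]-5-oxo-2,5-dihydrofuran-2-carboxylate (racemic); 5 6-(bromomethyl)-2,2-dimethyl-4H-1,3-benzodioxine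
Product: 11 methyl (2R)-4-(benzyloxy)-3-[4-(benzyloxy)phenyl]-2-[(2,2-dimethyl-4H-1,3-benzodioxin-6-yl)methyl]-5-oxo-2,5-dihydrofuran-2-carboxylate
Conditions: O-allyl-N-(9-anthracenylmethyl)cinchoninium or -cinchonidinium bromide (10 mol %, whichever pseudoenantiomer furnishes 11), Cs2CO3 (solid), toluene, −20 °C
Reagents that add atoms: none
Why: Asymmetric phase-transfer alkylation, in which the doubly activated C5–H (ester plus vinylogous lactone carbonyl) is deprotonated to a planar 2-oxidofuran dienolate whose chiral ammonium ion pair exposes one face to the bromide and so sets the quaternary (R)-centre, a reaction type established for lactone γ-carboxylates such as phthalide-3-carboxylates and for β-keto esters; attack at C5 instead of C3 is expected because the stronger alkoxy donor on C3 polarises the dienolate HOMO toward C5 and C5 attack restores the conjugated butenolide.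

Step 8
Reactants: 11 methyl (2R)-4-(benzyloxy)-3-[4-(benzyloxy)phenyl]-2-[(2,2-dimethyl-4H-1,3-benzodioxin-6-yl)methyl]-5-oxo-2,5-dihydrofuran-2-carboxylate
Product: 12 methyl (2R)-4-(benzyloxy)-3-[4-(benzyloxy)phenyl]-2-[4-hydroxy-3-(hydroxymethyl)benzyl]-5-oxo-2,5-dihydrofuran-2-carboxylate
Conditions: 1 N aq. HCl, THF, rt
Reagents that add atoms: none
Why: Acid hydrolysis of the isopropylidene ketal releases acetone and the salicyl alcohol, and dilute aqueous acid at room temperature should leave the benzyl ethers, the ester and the lactone untouched and is too weak to ionise the primary benzylic alcohol.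

Step 9
Reactants: 12 methyl (2R)-4-(benzyloxy)-3-[4-(benzyloxy)phenyl]-2-[4-hydroxy-3-(hydroxymethyl)benzyl]-5-oxo-2,5-dihydrofuran-2-carboxylate; 13 2-methylprop-1-enylboronic acid pinacol ester
Product: 15 methyl (2R)-4-(benzyloxy)-3-[4-(benzyloxy)phenyl]-2-{[(3S)-2,2-dimethyl-3-(4,4,5,5-tetramethyl-1,3,2-dioxaborolan-2-yl)-3,4-dihydro-2H-chromen-6-yl]methyl}-5-oxo-2,5-dihydrofuran-2-carboxylate, via o-quinone methide 14 (not isolated)
Conditions: 13 (3 equiv), imidodiphosphorimidate acid HN[P(=NSO2CF3)(3,3'-Ar2-BINOL-diolate)]2 with Ar = 3,5-(CF3)2C6H3 (5 mol %, used as the antipode that delivers 3'S), 5 Å MS, CHCl3, −20 °C to rt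
Reagents that add atoms: none
Why: Proposed new method: the confined acid protonates the benzylic hydroxyl of 12 and expels water to give o-quinone methide 14 as a hydrogen-bonded ion pair with the chiral anion; the boron-bearing sp2 carbon of 13 then bonds to the exocyclic methylene C4' while positive charge builds on the dimethyl-substituted carbon (tertiary, and stabilised by hyperconjugation with the adjacent C–B bond), which the quinone-methide oxygen captures. The closest known reaction type is the chiral Brønsted acid-catalysed inverse-electron-demand oxa-Diels–Alder reaction of o-quinone methides generated in situ from o-hydroxybenzyl alcohols with styrenes and 1,1-disubstituted alkenes; an alkenylboronate as the 2π partner is the untested element. The pyran ring closes by a concerted but asynchronous [4+2] cycloaddition (in the stepwise limit a 6-endo capture of the C2' cation by O1'), forming C4'–C3' and O1'–C2' in one operation. The boron-bearing C3' stereocentre (S) is set by the chiral anion, which stays bound to the quinone-methide oxygen and selects one enantiotopic face of the alkene; C5 is too remote to contribute, so the step is purely catalyst-controlled. Regioselectivity (oxygen to CMe2, carbon to CH–B) follows from the Markovnikov bias of the trisubstituted alkene reinforced by the β-boron effect, and chemoselectivity from the capped enol and remote phenol, the excess of 13 and a ring closure that should outrun loss of boron from the zwitterion.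

Step 10
Reactants: 15 methyl (2R)-4-(benzyloxy)-3-[4-(benzyloxy)phenyl]-2-{[(3S)-2,2-dimethyl-3-(4,4,5,5-tetramethyl-1,3,2-dioxaborolan-2-yl)-3,4-dihydro-2H-chromen-6-yl]methyl}-5-oxo-2,5-dihydrofuran-2-carboxylate
Product: 16 methyl (2R)-4-(benzyloxy)-3-[4-(benzyloxy)phenyl]-2-{[(3S)-3-hydroxy-2,2-dimethyl-3,4-dihydro-2H-chromen-6-yl]methyl}-5-oxo-2,5-dihydrofuran-2-carboxylate
Conditions: NaBO3·4H2O, THF/H2O (1:1), rt
Reagents that add atoms: sodium perborate, [Na+].[Na+].O[B-]1(O)OO[B-](O)(O)OO1
Why: Organoborane oxidation, in which hydroperoxide adds to boron and carbon migrates from boron to oxygen with retention, should give the (3'S)-alcohol, and the mild, weakly basic perborate should spare the methyl ester, the lactone and the enol ether.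

Step 11
Reactants: 16 methyl (2R)-4-(benzyloxy)-3-[4-(benzyloxy)phenyl]-2-{[(3S)-3-hydroxy-2,2-dimethyl-3,4-dihydro-2H-chromen-6-yl]methyl}-5-oxo-2,5-dihydrofuran-2-carboxylate
Product: 17 methyl (2R)-4-hydroxy-2-{[(3S)-3-hydroxy-2,2-dimethyl-3,4-dihydro-2H-chromen-6-yl]methyl}-3-(4-hydroxyphenyl)-5-oxo-2,5-dihydrofuran-2-carboxylate
Conditions: H2 (1 atm), Pd/C (10 wt %), EtOAc/MeOH, rt
Reagents that add atoms: none
Why: Catalytic hydrogenolysis cleaves the aryl benzyl ether and the enol benzyl ether to toluene, while the tetrasubstituted conjugated butenolide alkene, the non-benzylic C–O bonds of the chroman and both stereocentres should be untouched at one atmosphere.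

Compound list
1 | methyl 3-formyl-4-hydroxybenzoate | COC(=O)c1ccc(O)c(C=O)c1 | starting material
2 | methyl 4-hydroxy-3-(hydroxymethyl)benzoate | COC(=O)c1ccc(O)c(CO)c1 | intermediate
3 | methyl 2,2-dimethyl-4H-1,3-benzodioxine-6-carboxylate | COC(=O)c1ccc2c(c1)COC(C)(C)O2 | intermediate
4 | (2,2-dimethyl-4H-1,3-benzodioxin-6-yl)methanol | OCc1ccc2c(c1)COC(C)(C)O2 | intermediate
5 | 6-(bromomethyl)-2,2-dimethyl-4H-1,3-benzodioxine | BrCc1ccc2c(c1)COC(C)(C)O2 | intermediate
6 | 4-hydroxyphenylpyruvic acid | OC(=O)C(=O)Cc1ccc(O)cc1 | starting material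
7 | methyl glyoxylate | COC(=O)C=O | starting material
8 | 4-hydroxy-3-(4-hydroxyphenyl)-5-methoxy-2,5-dioxopentanoic acid (aldol adduct, diastereomer mixture, not isolated) | COC(=O)C(O)C(c1ccc(O)cc1)C(=O)C(=O)O | intermediate
9 | methyl 4-hydroxy-3-(4-hydroxyphenyl)-5-oxo-2,5-dihydrofuran-2-carboxylate (racemic) | COC(=O)C1OC(=O)C(O)=C1c1ccc(O)cc1 | intermediate
10 | methyl 4-(benzyloxy)-3-[4-(benzyloxy)phenyl]-5-oxo-2,5-dihydrofuran-2-carboxylate (racemic) | COC(=O)C1OC(=O)C(OCc2ccccc2)=C1c1ccc(OCc2ccccc2)cc1 | intermediate
11 | methyl (2R)-4-(benzyloxy)-3-[4-(benzyloxy)phenyl]-2-[(2,2-dimethyl-4H-1,3-benzodioxin-6-yl)methyl]-5-oxo-2,5-dihydrofuran-2-carboxylate | COC(=O)[C@]1(Cc2ccc3c(c2)COC(C)(C)O3)OC(=O)C(OCc2ccccc2)=C1c1ccc(OCc2ccccc2)cc1 | intermediate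
12 | methyl (2R)-4-(benzyloxy)-3-[4-(benzyloxy)phenyl]-2-[4-hydroxy-3-(hydroxymethyl)benzyl]-5-oxo-2,5-dihydrofuran-2-carboxylate | COC(=O)[C@]1(Cc2ccc(O)c(CO)c2)OC(=O)C(OCc2ccccc2)=C1c1ccc(OCc2ccccc2)cc1 | intermediate
13 | 2-methylprop-1-enylboronic acid pinacol ester | CC(C)=CB1OC(C)(C)C(C)(C)O1 | starting material
14 | methyl (2R)-4-(benzyloxy)-3-[4-(benzyloxy)phenyl]-2-[(3-methylidene-4-oxocyclohexa-1,5-dien-1-yl)methyl]-5-oxo-2,5-dihydrofuran-2-carboxylate (o-quinone methide, not isolated) | COC(=O)[C@]1(CC2=CC(=C)C(=O)C=C2)OC(=O)C(OCc2ccccc2)=C1c1ccc(OCc2ccccc2)cc1 | intermediate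
15 | methyl (2R)-4-(benzyloxy)-3-[4-(benzyloxy)phenyl]-2-{[(3S)-2,2-dimethyl-3-(4,4,5,5-tetramethyl-1,3,2-dioxaborolan-2-yl)-3,4-dihydro-2H-chromen-6-yl]methyl}-5-oxo-2,5-dihydrofuran-2-carboxylate | COC(=O)[C@]1(Cc2ccc3c(c2)C[C@H](B2OC(C)(C)C(C)(C)O2)C(C)(C)O3)OC(=O)C(OCc2ccccc2)=C1c1ccc(OCc2ccccc2)cc1 | intermediate
16 | methyl (2R)-4-(benzyloxy)-3-[4-(benzyloxy)phenyl]-2-{[(3S)-3-hydroxy-2,2-dimethyl-3,4-dihydro-2H-chromen-6-yl]methyl}-5-oxo-2,5-dihydrofuran-2-carboxylate | COC(=O)[C@]1(Cc2ccc3c(c2)C[C@H](O)C(C)(C)O3)OC(=O)C(OCc2ccccc2)=C1c1ccc(OCc2ccccc2)cc1 | intermediate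
17 | methyl (2R)-4-hydroxy-2-{[(3S)-3-hydroxy-2,2-dimethyl-3,4-dihydro-2H-chromen-6-yl]methyl}-3-(4-hydroxyphenyl)-5-oxo-2,5-dihydrofuran-2-carboxylate | COC(=O)[C@]1(Cc2ccc3c(c2)C[C@H](O)C(C)(C)O3)OC(=O)C(O)=C1c1ccc(O)cc1 | target

Total step count: 11.
Longest linear sequence: 9 steps (steps 1, 2, 3, 4, 7, 8, 9, 10, 11 from compound 1); the butenolide arm from 6 and 7 joins at step 7.

Steps most likely to fail

1. Step 9, the one step that goes beyond known chemistry. Ionisation of the primary benzylic alcohol may be slow. The zwitterion may shed boron before the ring closes, which would be an ipso-substitution leading to a prenylated phenol. Facial discrimination of a trisubstituted alkene by the chiral anion may be poor, and because C5 is remote the resulting C3' epimers would be hard to separate. The fallback uses known chemistry, sets out from 12 and returns at 17. The benzylic alcohol of 12 would be oxidised with MnO2 (CH2Cl2, rt) to the salicylaldehyde F1. Condensation of F1 with 2-methylprop-1-enylboronic acid and dibenzylamine (dioxane, 90 °C) should give the 2,2-dimethyl-2H-chromene F2 by Petasis-type alkenyl transfer, loss of the amine and oxa-6π electrocyclisation. Jacobsen–Katsuki epoxidation of F2 (NaOCl, (S,S)-N,N'-bis(3,5-di-tert-butylsalicylidene)-1,2-cyclohexanediaminomanganese chloride, CH2Cl2, 0 °C), for which 2,2-dimethylchromenes are the privileged substrates, is expected to give the (3'S,4'S)-epoxide F3. Hydrogenation of F3 over Pd/C should then cleave the benzylic C4'–O bond of the epoxide and both benzyl ethers in one flask, leaving the C3' carbinol intact and arriving at 17.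

2. Step 7. Facial discrimination inside the chiral ion pair may be poor, and some attack through C3 of the dienolate may compete. The fallback sets out from 10 and 5 and returns at 11. Benzylation under achiral phase-transfer conditions (Bu4NBr, K2CO3, toluene, rt) would give the racemic benzylation product F4. Preparative chromatography on a chiral stationary phase would then separate 11 from its (2S)-enantiomer F5.

3. Step 6. Once both oxygens are capped, carbonate may deprotonate C5–H of the product and over-alkylation at carbon may erode the yield. The fallback sets out from 9 and returns at 10. It replaces base-mediated alkylation by a double Mitsunobu etherification (BnOH, PPh3, diisopropyl azodicarboxylate, THF, 0 °C to rt), which engages only the acidic enol and phenol hydroxyls in the absence of carbonate; no new compound arises (F0).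

Further compounds
F1 | step 9 | methyl (2R)-4-(benzyloxy)-3-[4-(benzyloxy)phenyl]-2-(3-formyl-4-hydroxybenzyl)-5-oxo-2,5-dihydrofuran-2-carboxylate | COC(=O)[C@]1(Cc2ccc(O)c(C=O)c2)OC(=O)C(OCc2ccccc2)=C1c1ccc(OCc2ccccc2)cc1
F2 | step 9 | methyl (2R)-4-(benzyloxy)-3-[4-(benzyloxy)phenyl]-2-[(2,2-dimethyl-2H-chromen-6-yl)methyl]-5-oxo-2,5-dihydrofuran-2-carboxylate | COC(=O)[C@]1(Cc2ccc3c(c2)C=CC(C)(C)O3)OC(=O)C(OCc2ccccc2)=C1c1ccc(OCc2ccccc2)cc1
F3 | step 9 | methyl (2R)-4-(benzyloxy)-3-[4-(benzyloxy)phenyl]-2-{[(3S,4S)-3,4-epoxy-2,2-dimethyl-3,4-dihydro-2H-chromen-6-yl]methyl}-5-oxo-2,5-dihydrofuran-2-carboxylate | COC(=O)[C@]1(Cc2ccc3c(c2)[C@@H]2O[C@@H]2C(C)(C)O3)OC(=O)C(OCc2ccccc2)=C1c1ccc(OCc2ccccc2)cc1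
F4 | step 7 | methyl 4-(benzyloxy)-3-[4-(benzyloxy)phenyl]-2-[(2,2-dimethyl-4H-1,3-benzodioxin-6-yl)methyl]-5-oxo-2,5-dihydrofuran-2-carboxylate (racemic) | COC(=O)C1(Cc2ccc3c(c2)COC(C)(C)O3)OC(=O)C(OCc2ccccc2)=C1c1ccc(OCc2ccccc2)cc1
F5 | step 7 | methyl (2S)-4-(benzyloxy)-3-[4-(benzyloxy)phenyl]-2-[(2,2-dimethyl-4H-1,3-benzodioxin-6-yl)methyl]-5-oxo-2,5-dihydrofuran-2-carboxylate | COC(=O)[C@@]1(Cc2ccc3c(c2)COC(C)(C)O3)OC(=O)C(OCc2ccccc2)=C1c1ccc(OCc2ccccc2)cc1
F0 | step 6 | none | none
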